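**Retrosynthetic overview**

1. Manuifolin E ⇒ (MOM removal) ⇒ both aryl–C(CH3)2CH=CH2 bonds, at C6 and C5′, are cut back to a 6,5′-dibromide (twofold γ-selective prenyl Suzuki–Miyaura coupling) ⇒ (NBS) ⇒ (3R)-7,2′,4′-tris(MOM-oxy)isoflavan.
2. Key disconnection C3–C1′: an enantioselective Pd-catalysed reductive Heck hydroarylation of 7-(MOM-oxy)-2H-chromene with 1-iodo-2,4-bis(MOM-oxy)benzene joins ring B to the chroman and sets C3, the only stereocentre.
3. Enabling feature: C3 is flanked by C4, an unsubstituted benzylic CH2 on ring A, so ring C can be carried as its C3=C4 styrenic alkene. Aryl–Pd adds aryl to C3 and Pd to C4; the syn adduct has no syn β-hydrogen (C3–H is anti, C4a is aromatic), so formate reduces it to the C4 methylene.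
4. Rings A and B are both 4-alkylresorcinol ethers, so C6 and C5′ (para to O1 and to the 2′-oxygen) are the innate bromination sites. The Heck-reactive vinyl groups are therefore introduced only after the key step.
5. Ring order: rings A and B are bought as arenes; pyran ring C is closed in step 2 (oxa-Michael/Wittig on a salicylaldehyde); no ring is formed afterwards.

Key step: step 4

Remark (assumption): 4-iodoresorcinol, vinyltriphenylphosphonium bromide and prenylboronic acid pinacol ester are taken as catalogue compounds; isoflavan numbering is used (O1, C2, C3, C4, C4a–C8a for rings C/A; C1′–C6′ for ring B).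

**Route**

Step 1
Reactants: 1 2,4-dihydroxybenzaldehyde
Product: 2 2-hydroxy-4-(methoxymethoxy)benzaldehyde
Conditions: MOMCl (1.05 equiv), K2CO3, acetone, 0 °C to rt
Reagents that add atoms: chloromethyl methyl ether (MOMCl), COCCl
Why: Williamson-type MOM protection should be selective for the 4-OH, because the 2-OH is held in an intramolecular hydrogen bond to the formyl group and is the weaker nucleophile under carbonate conditions; no stereocentre is formed.

Step 2
Reactants: 2 2-hydroxy-4-(methoxymethoxy)benzaldehyde; 3 vinyltriphenylphosphonium bromide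
Product: 5 7-(methoxymethoxy)-2H-chromene, via phosphonium ylide 4 (not isolated)
Conditions: NaH, THF, 0 °C; then 3 (1.2 equiv), THF–DMF, 65 °C
Reagents that add atoms: none
Why: Schweizer chromene synthesis, in which the phenoxide adds to the vinylphosphonium salt (oxa-Michael) to give ylide 4 and an intramolecular Wittig olefination of the ortho-formyl group closes pyran ring C with the alkene at C3=C4; no stereocentre is formed.

Step 3
Reactants: 6 4-iodoresorcinol
Product: 7 1-iodo-2,4-bis(methoxymethoxy)benzene
Conditions: NaH (2.4 equiv), DMF, 0 °C; MOMCl (2.4 equiv), 0 °C to rt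
Reagents that add atoms: chloromethyl methyl ether (MOMCl), COCCl
Why: Twofold Williamson-type MOM protection after irreversible deprotonation of both phenols should proceed cleanly and leave the C–I bond untouched.

Step 4
Reactants: 5 7-(methoxymethoxy)-2H-chromene (1.3 equiv); 7 1-iodo-2,4-bis(methoxymethoxy)benzene
Product: 8 (3R)-3-[2,4-bis(methoxymethoxy)phenyl]-7-(methoxymethoxy)chromane
Conditions: Pd(dba)2 (5 mol %), chiral bisphosphine monoxide L* (e.g. Xyl-SDP(O), 6 mol %, antipode chosen for 3R), HCO2Na (2 equiv), ethylene glycol–dioxane, 60 °C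
Reagents that add atoms: none
Why: Proposed new method: oxidative addition of 7 to Pd(0)L* and iodide dissociation (protic medium, hemilabile P,O ligand) should give a cationic aryl–Pd species that inserts the C3=C4 alkene of 5 syn, aryl to C3 and Pd to benzylic C4 (η3-benzyl stabilised by ring A), after which formate binds, loses CO2 and the Pd–H reductively eliminates the C4–H bond, i.e. a reductive Heck hydroarylation. The closest known reactions are the Pd-catalysed oxyarylation of 2H-chromenes with 2-halophenols to pterocarpans (same C3-aryl/C4-Pd regiochemistry), formate-terminated reductive Heck hydroarylations of cyclic styrenes, and ligand-controlled enantioselective intermolecular Heck and reductive Heck arylations of cyclic alkenes; new is the enantioselective reductive version on a 2H-chromene. No ring is closed. The single new stereocentre C3 is set in the migratory insertion, where the chiral ligand differentiates the two enantiotopic faces of the planar chromene; the absolute sense is not predicted, so the ligand antipode is fixed after a first run. The step needs regioselectivity (aryl to C3, not C4), secured by conjugation of C4 with ring A; reduction instead of β-hydride elimination, secured because the C3–H is anti to Pd after syn addition and C4a bears no hydrogen; and chemoselectivity for one alkene, secured because the 1,1-dimethylallyl groups are not yet present.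

Step 5
Reactants: 8 (3R)-3-[2,4-bis(methoxymethoxy)phenyl]-7-(methoxymethoxy)chromane
Product: 9 (3R)-6-bromo-3-[5-bromo-2,4-bis(methoxymethoxy)phenyl]-7-(methoxymethoxy)chromane
Conditions: NBS (2.05 equiv), MeCN, −10 to 0 °C, dark
Reagents that add atoms: N-bromosuccinimide (NBS), O=C1CCC(=O)N1Br
Why: Electrophilic aromatic bromination with NBS in a polar solvent should go para to an alkoxy group, and C6 (para to O1, ortho to 7-OMOM) and C5′ (para to 2′-OMOM, ortho to 4′-OMOM) are the most activated unhindered CH positions of the two resorcinol-type rings, whereas C8 and C3′ lie between two oxygens and C3 is not touched.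

Step 6
Reactants: 9 (3R)-6-bromo-3-[5-bromo-2,4-bis(methoxymethoxy)phenyl]-7-(methoxymethoxy)chromane; 10 prenylboronic acid pinacol ester (3 equiv)
Product: 11 (3R)-3-[2,4-bis(methoxymethoxy)-5-(2-methylbut-3-en-2-yl)phenyl]-7-(methoxymethoxy)-6-(2-methylbut-3-en-2-yl)chromane
Conditions: Pd precatalyst with a γ-selective ligand (dialkylbiarylphosphine or D-t-BPF type, 5 mol % per C–Br), aq K3PO4, THF, 40 °C
Reagents that add atoms: none
Why: γ-Selective allyl–aryl Suzuki–Miyaura coupling, in which SE2′ transmetalation of the prenylboronate places Pd on the tertiary carbon and reductive elimination from this σ-allyl complex outruns its equilibration, is a known ligand-controlled way to turn aryl bromides into 1,1-dimethylallyl arenes, and the remote C3 stereocentre is unaffected.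

Step 7
Reactants: 11 (3R)-3-[2,4-bis(methoxymethoxy)-5-(2-methylbut-3-en-2-yl)phenyl]-7-(methoxymethoxy)-6-(2-methylbut-3-en-2-yl)chromane
Product: 12 Manuifolin E, (3R)-3-[2,4-dihydroxy-5-(2-methylbut-3-en-2-yl)phenyl]-6-(2-methylbut-3-en-2-yl)chroman-7-ol
Conditions: HCl (2 M), MeOH–THF, rt to 40 °C; NaHCO3 quench at full conversion
Reagents that add atoms: none
Why: Acid-catalysed acetal exchange with methanol should remove the three MOM ethers as dimethoxymethane under conditions too mild to protonate the monosubstituted alkenes of the 1,1-dimethylallyl groups, and the non-acidic C3 stereocentre is retained.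

**Compound list**

1 | 2,4-dihydroxybenzaldehyde | O=Cc1ccc(O)cc1O | starting material
2 | 2-hydroxy-4-(methoxymethoxy)benzaldehyde | COCOc1ccc(C=O)c(O)c1 | intermediate
3 | vinyltriphenylphosphonium bromide | C=C[P+](c1ccccc1)(c1ccccc1)c1ccccc1.[Br-] | starting material
4 | [2-(2-formyl-5-(methoxymethoxy)phenoxy)ethylidene]triphenylphosphorane | COCOc1ccc(C=O)c(OCC=P(c2ccccc2)(c2ccccc2)c2ccccc2)c1 | intermediate
5 | 7-(methoxymethoxy)-2H-chromene | COCOc1ccc2C=CCOc2c1 | intermediate
6 | 4-iodoresorcinol (4-iodobenzene-1,3-diol) | Oc1ccc(I)c(O)c1 | starting material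
7 | 1-iodo-2,4-bis(methoxymethoxy)benzene | COCOc1ccc(I)c(OCOC)c1 | intermediate
8 | (3R)-3-[2,4-bis(methoxymethoxy)phenyl]-7-(methoxymethoxy)chromane | COCOc1ccc2c(c1)OC[C@@H](c1ccc(OCOC)cc1OCOC)C2 | intermediate
9 | (3R)-6-bromo-3-[5-bromo-2,4-bis(methoxymethoxy)phenyl]-7-(methoxymethoxy)chromane | Brc1cc2c(cc1OCOC)OC[C@@H](c1cc(Br)c(OCOC)cc1OCOC)C2 | intermediate
10 | prenylboronic acid pinacol ester, 4,4,5,5-tetramethyl-2-(3-methylbut-2-en-1-yl)-1,3,2-dioxaborolane | CC(C)=CCB1OC(C)(C)C(C)(C)O1 | starting material
11 | (3R)-3-[2,4-bis(methoxymethoxy)-5-(2-methylbut-3-en-2-yl)phenyl]-7-(methoxymethoxy)-6-(2-methylbut-3-en-2-yl)chromane | C=CC(C)(C)c1cc2c(cc1OCOC)OC[C@@H](c1cc(C(C)(C)C=C)c(OCOC)cc1OCOC)C2 | intermediate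
12 | Manuifolin E, (3R)-3-[2,4-dihydroxy-5-(2-methylbut-3-en-2-yl)phenyl]-6-(2-methylbut-3-en-2-yl)chroman-7-ol | C=CC(C)(C)c1cc2c(cc1O)OC[C@@H](c1cc(C(C)(C)C=C)c(O)cc1O)C2 | target

**Step count and risks**

Total steps: 7. Longest linear sequence: 6 (steps 1, 2, 4, 5, 6, 7).

Steps most likely to fail:

Step 4 (labelled). What may go wrong: poor enantiofacial discrimination in the migratory insertion, reduction of the aryl–palladium species by formate before it meets the alkene, or Pd–H-mediated migration of the C3=C4 bond of 5 into the enol-ether position. The fallback uses known, stereoconvergent chemistry; it sets out from iodide 7 and returns at 8. Commercial 7-hydroxychroman-4-one F1 is protected (MOMCl, i-Pr2NEt, CH2Cl2) to 7-(methoxymethoxy)chroman-4-one F2. Pd-catalysed ketone α-arylation of F2 with 7 (Pd2(dba)3, XPhos, NaOt-Bu, THF, 60 °C) should give racemic 3-[2,4-bis(methoxymethoxy)phenyl]-7-(methoxymethoxy)chroman-4-one F3. Ru(II)–TsDPEN transfer hydrogenation (HCO2H/Et3N) with dynamic kinetic resolution through the enolisable C3 should funnel both enantiomers into (3R,4R)-cis-3-[2,4-bis(methoxymethoxy)phenyl]-7-(methoxymethoxy)chroman-4-ol F4, with the catalyst antipode chosen accordingly. Hydrogenolysis of the benzylic C4–O bond (H2, Pd/C, EtOAc–EtOH) then gives 8.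

Step 6. What may go wrong: erosion of γ-selectivity towards linear prenyl arenes, or stalling after one coupling because both bromides are electron-rich and flanked by an ortho MOM ether while a quaternary carbon must be formed. The fallback sets out from dibromide 9 and returns at 11. Twofold Pd-catalysed α-arylation of the lithium enolate of methyl isobutyrate (LiNCy2, Pd(dba)2, P(t-Bu)3, toluene, rt) should give methyl 2-[(3R)-3-[5-(1-methoxy-2-methyl-1-oxopropan-2-yl)-2,4-bis(methoxymethoxy)phenyl]-7-(methoxymethoxy)chroman-6-yl]-2-methylpropanoate F5. DIBAL-H (toluene, −78 °C) should give 2-[(3R)-3-[2,4-bis(methoxymethoxy)-5-(2-methyl-1-oxopropan-2-yl)phenyl]-7-(methoxymethoxy)chroman-6-yl]-2-methylpropanal F6. Twofold Wittig methylenation (Ph3P=CH2, THF, 0 °C) then completes both 1,1-dimethylallyl groups and gives 11.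

Step 7. What may go wrong: acid-promoted addition of the freed ortho-phenols to the neighbouring vinyl groups (cycloetherification), or alkene isomerisation during acetal cleavage. The fallback moves the acid step in front of the alkene installation; it sets out from 9 and returns at 12. HCl in MeOH, with no alkene yet present, should give (3R)-6-bromo-3-(5-bromo-2,4-dihydroxyphenyl)chroman-7-ol F7. Silylation (TBSCl, imidazole, DMF) should give (3R)-6-bromo-3-[5-bromo-2,4-bis(tert-butyldimethylsilyloxy)phenyl]-7-(tert-butyldimethylsilyloxy)chromane F8. The γ-selective coupling of step 6 with 10 should give (3R)-3-[2,4-bis(tert-butyldimethylsilyloxy)-5-(2-methylbut-3-en-2-yl)phenyl]-7-(tert-butyldimethylsilyloxy)-6-(2-methylbut-3-en-2-yl)chromane F9. Buffered fluoride (TBAF/AcOH, THF, 0 °C) then frees 12 without acid.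

**Further compounds**

F1 | step 4 | 7-hydroxychroman-4-one | O=C1CCOc2cc(O)ccc12
F2 | step 4 | 7-(methoxymethoxy)chroman-4-one | COCOc1ccc2C(=O)CCOc2c1
F3 | step 4 | rac-3-[2,4-bis(methoxymethoxy)phenyl]-7-(methoxymethoxy)chroman-4-one | COCOc1ccc2C(=O)C(c3ccc(OCOC)cc3OCOC)COc2c1
F4 | step 4 | (3R,4R)-cis-3-[2,4-bis(methoxymethoxy)phenyl]-7-(methoxymethoxy)chroman-4-ol | COCOc1ccc2c(c1)OC[C@@H](c1ccc(OCOC)cc1OCOC)[C@H]2O
F5 | step 6 | methyl 2-[(3R)-3-[5-(1-methoxy-2-methyl-1-oxopropan-2-yl)-2,4-bis(methoxymethoxy)phenyl]-7-(methoxymethoxy)chroman-6-yl]-2-methylpropanoate | COC(=O)C(C)(C)c1cc2c(cc1OCOC)OC[C@@H](c1cc(C(C)(C)C(=O)OC)c(OCOC)cc1OCOC)C2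
F6 | step 6 | 2-[(3R)-3-[2,4-bis(methoxymethoxy)-5-(2-methyl-1-oxopropan-2-yl)phenyl]-7-(methoxymethoxy)chroman-6-yl]-2-methylpropanal | O=CC(C)(C)c1cc2c(cc1OCOC)OC[C@@H](c1cc(C(C)(C)C=O)c(OCOC)cc1OCOC)C2
F7 | step 7 | (3R)-6-bromo-3-(5-bromo-2,4-dihydroxyphenyl)chroman-7-ol | Brc1cc2c(cc1O)OC[C@@H](c1cc(Br)c(O)cc1O)C2
F8 | step 7 | (3R)-6-bromo-3-[5-bromo-2,4-bis(tert-butyldimethylsilyloxy)phenyl]-7-(tert-butyldimethylsilyloxy)chromane | Brc1cc2c(cc1O[Si](C)(C)C(C)(C)C)OC[C@@H](c1cc(Br)c(O[Si](C)(C)C(C)(C)C)cc1O[Si](C)(C)C(C)(C)C)C2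
F9 | step 7 | (3R)-3-[2,4-bis(tert-butyldimethylsilyloxy)-5-(2-methylbut-3-en-2-yl)phenyl]-7-(tert-butyldimethylsilyloxy)-6-(2-methylbut-3-en-2-yl)chromane | C=CC(C)(C)c1cc2c(cc1O[Si](C)(C)C(C)(C)C)OC[C@@H](c1cc(C(C)(C)C=C)c(O[Si](C)(C)C(C)(C)C)cc1O[Si](C)(C)C(C)(C)C)C2
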